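**Plan**

- Retrosynthesis: one operation cuts two bonds. These are the C–C bond between the benzylic CH2 of the alcohol half and the next chain CH2, and the acyl C–O bond of the ester. The pieces are a 3,4-dimethoxybenzyl carbanion, oxirane and a 3-(3,4-dimethoxyphenyl)propanoyl cation.
- Enabling feature: in the propyl chain the ester oxygen sits on the carbon next to the chain carbon of the new C–C bond, so this O–CH2–CH2 unit is an opened oxirane. The other carbon of that bond is benzylic to the 3,4-dimethoxyphenyl ring and can carry magnesium.
- Forward: alcohol 1 gives chloride 2 and acid 3 gives acid chloride 4. In one flask, magnesium inserts into 2, the benzylic carbon opens oxirane 5 (C–C bond), and the resulting magnesium alkoxide is O-acylated by 4 (ester bond) to give the target.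
- No ring arises and the target is achiral, so no stereocentre has to be set. No helper group has to be removed, because the ring strain of oxirane and the C–Mg and C–Cl activation are used up in the event.
- Assumption: 1, 3 and oxirane (as its solution in THF) are bought; 2 is made fresh because electron-rich benzylic chlorides keep poorly.

Key step: step 3

**Step 1**
Reactants: 1 (3,4-dimethoxyphenyl)methanol
Product: 2 4-(chloromethyl)-1,2-dimethoxybenzene
Conditions: SOCl2 (1.2 equiv), CH2Cl2, 0 °C → rt; evaporation, toluene chase, used at once
Reagents that add atoms: thionyl chloride, O=S(Cl)Cl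
Why: Deoxychlorination of a benzylic alcohol with thionyl chloride through the chlorosulfite should be fast at this electron-rich benzylic carbon and leaves the aryl methyl ethers untouched, so crude 2 can be taken on directly.

**Step 2**
Reactants: 3 3-(3,4-dimethoxyphenyl)propanoic acid
Product: 4 3-(3,4-dimethoxyphenyl)propanoyl chloride
Conditions: (COCl)2 (1.2 equiv), DMF (cat.), CH2Cl2, 0 °C → rt; evaporation, used crude
Reagents that add atoms: oxalyl chloride, O=C(Cl)C(=O)Cl
Why: Acid chloride formation by Vilsmeier-type (chloroiminium) activation runs without a Lewis acid, so the electron-rich ring should not undergo Friedel–Crafts cyclisation to the indanone.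

**Step 3**
Reactants: 2 4-(chloromethyl)-1,2-dimethoxybenzene; 5 oxirane; 4 3-(3,4-dimethoxyphenyl)propanoyl chloride
Product: 8 3-(3,4-dimethoxyphenyl)propyl 3-(3,4-dimethoxyphenyl)propanoate, via benzylic Grignard reagent 6 (not isolated), via chloromagnesium alkoxide 7 (not isolated)
Conditions: i) Mg turnings (excess, I2-activated), 2-MeTHF, 0 °C, slow addition of dilute 2; solution decanted from Mg and titrated; ii) 5 (1.3 equiv, THF solution), CuI (5 mol %), −30 → 0 °C, then N2 purge of excess 5; iii) 4 (1.0 equiv to titre), DMAP (cat.), 0 °C → rt; aq. NH4Cl
Reagents that add atoms: none
Why: Magnesium inserts into the benzylic C–Cl bond of 2 to give 6, whose benzylic carbon (as a cuprate under CuI catalysis) opens oxirane 5 by SN2 attack at a ring CH2, which forms the C(benzylic)–CH2 bond and leaves the chloromagnesium alkoxide 7; addition–elimination of 7 on acid chloride 4 then forms the ester, so three components are joined in one flask. The closest known reaction type is the two-carbon homologation of a Grignard reagent with ethylene oxide, followed by trapping of the magnesium alkoxide with an acyl chloride. No ring is closed (one is opened) and no stereocentre is formed, so neither a mode of closure nor a control element is involved, and the symmetry of oxirane removes any regiochemical question at the electrophile. The step needs attack from the benzylic carbon and not from the ortho ring carbon, and opening of the oxirane by carbon and not by chloride, both of which the soft copper-mediated SN2 pathway at low temperature should secure. It also needs O-acylation without ketone formation, which is secured by the slight excess of 5 that consumes every C–Mg bond before 4 is added and by purging the remaining volatile 5 so that 4 is not diverted to a 2-chloroethyl ester. Wurtz homocoupling during the formation of 6 should be held down by slow addition of dilute 2 to excess activated magnesium at 0 °C in 2-MeTHF.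

**Compound list**

1 | (3,4-dimethoxyphenyl)methanol (veratryl alcohol) | COc1ccc(CO)cc1OC | starting material
2 | 4-(chloromethyl)-1,2-dimethoxybenzene (3,4-dimethoxybenzyl chloride) | COc1ccc(CCl)cc1OC | intermediate
3 | 3-(3,4-dimethoxyphenyl)propanoic acid | COc1ccc(CCC(=O)O)cc1OC | starting material
4 | 3-(3,4-dimethoxyphenyl)propanoyl chloride | COc1ccc(CCC(=O)Cl)cc1OC | intermediate
5 | oxirane (ethylene oxide) | C1CO1 | starting material
6 | (3,4-dimethoxybenzyl)magnesium chloride | COc1ccc(C[Mg]Cl)cc1OC | intermediate
7 | chloromagnesium 3-(3,4-dimethoxyphenyl)propan-1-olate | COc1ccc(CCCO[Mg]Cl)cc1OC | intermediate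
8 | 3-(3,4-dimethoxyphenyl)propyl 3-(3,4-dimethoxyphenyl)propanoate | COc1ccc(CCCOC(=O)CCc2ccc(OC)c(OC)c2)cc1OC | target

**Total step count:** 3
**Longest linear sequence:** 2 steps (1 → 2 → 8, or 3 → 4 → 8)

**Steps most likely to fail**

Step 3. What may go wrong: Wurtz-type homocoupling during the magnesium insertion, opening of the oxirane by chloride in place of carbon, or slow O-acylation of the aggregated magnesium alkoxide. The fallback uses no organomagnesium and builds the same benzylic C–C bond first as a C=C bond. It sets out from 4, which is treated with allyl alcohol (C=CCO), Et3N and DMAP (cat.) in CH2Cl2 at 0 °C to give allyl 3-(3,4-dimethoxyphenyl)propanoate F1. Olefin cross-metathesis of F1 with an excess of 3,4-dimethoxystyrene (C=Cc1ccc(OC)c(OC)c1) under a second-generation Grubbs catalyst in CH2Cl2 at 40 °C should give (E)-3-(3,4-dimethoxyphenyl)prop-2-en-1-yl 3-(3,4-dimethoxyphenyl)propanoate F2. Hydrogenation of the alkene over Wilkinson's catalyst (H2, RhCl(PPh3)3, benzene/EtOH, rt), chosen because it should not cleave the allylic C–O bond, comes back to the route at 8.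

Step 1. What may go wrong: acid-promoted Friedel–Crafts self-alkylation (oligomerisation) or hydrolysis of the electron-rich benzylic chloride during concentration. The fallback is halide-free and sets out from 1. O-Methylation (NaH, MeI, THF) gives 4-(methoxymethyl)-1,2-dimethoxybenzene F3, a stable ether. Reductive cleavage of its benzylic C–O bond with lithium and catalytic naphthalene in THF at −40 °C should give (3,4-dimethoxybenzyl)lithium F4, and transmetalation with anhydrous MgCl2 comes back to the route at 6. The lithium methoxide formed beside F4 would take up a second equivalent of 4 in step 3 as the methyl ester, which would be removed by chromatography.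

Step 2. What may go wrong: Friedel–Crafts cyclisation of the acid chloride onto its own electron-rich ring during concentration, or hydrolysis on handling. The fallback uses a milder acyl donor and sets out from 3. Treatment with 1,1'-carbonyldiimidazole in THF at rt gives 3-(3,4-dimethoxyphenyl)-1-(1H-imidazol-1-yl)propan-1-one F5. F5 is added to alkoxide 7 in step 3 in place of 4 and comes back to the route at 8.

**Further compounds**

F1 | step 3 | allyl 3-(3,4-dimethoxyphenyl)propanoate | C=CCOC(=O)CCc1ccc(OC)c(OC)c1
F2 | step 3 | (E)-3-(3,4-dimethoxyphenyl)prop-2-en-1-yl 3-(3,4-dimethoxyphenyl)propanoate | COc1ccc(/C=C/COC(=O)CCc2ccc(OC)c(OC)c2)cc1OC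
F3 | step 1 | 4-(methoxymethyl)-1,2-dimethoxybenzene | COCc1ccc(OC)c(OC)c1
F4 | step 1 | (3,4-dimethoxybenzyl)lithium | [Li]Cc1ccc(OC)c(OC)c1
F5 | step 2 | 3-(3,4-dimethoxyphenyl)-1-(1H-imidazol-1-yl)propan-1-one | COc1ccc(CCC(=O)n2ccnc2)cc1OC
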